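The beta run was what I had when the three flasks were set up.

| setting | beta | Thursday's | Tuesday's | Sunday's |
|---|---|---|---|---|
| starting complex | 0.11 M | 0.11 M | 0.11 M | 0.11 M |
| incoming ligand | 0.067 M | 0.220 M | 0.130 M | 0.170 M |
| remark | run made earlier |  |  |  |
| time |  | 15 min | 15 min | 15 min |

- beta (time / min: starting complex / %, complex with two exchanged / %): 0.833: 96, 0; 1.50: 92, 1; 3.00: 88, 1; 6.00: 71, 2; 10.0: 60, 1

(scatter of a reading: 2 percentage points)

- a reading or a percentage of complex with two exchanged counts all its forms, free or not
- what has gone from starting complex into another species counts as reacted, even if it can come back
- no earlier run changes the charge of incoming ligand; that part of a forecast is a guess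

- part of the starting complex that has reacted at the end, Thursday's
- part of the starting complex that has reacted at the end, Tuesday's
- part of the starting complex that has reacted at the end, Sunday's
- what raising the concentration of incoming ligand from its lowest to its highest value here does to the part of the starting complex that has reacted (changes below 5 percentage points count as none) (it falls / no change / it rises)

The beta run gave one clock. Starting complex fell steadily, and its last reading gives a first-order constant:

k_b = −ln(60%) / 10.0 min = 0.0511 min⁻¹

The earlier readings lie around that value within their scatter. The beta run held 0.067 M of incoming ligand against 0.11 M of starting complex, so the ligand was in no excess there and this is no pseudo-first-order case. I froze [incoming ligand] at its charge all the same, as a working assumption of my own that the steady constant does not prove. I also made the loss proportional to that charge, and this is my guess, since no earlier run changes it: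

κ = k_b / 0.067 M = 0.762 L mol⁻¹ min⁻¹

I call κ the loss constant per ligand, the first-order loss of starting complex per unit of [incoming ligand]. Its inverse, taken with a charge, is the life of the starting complex, and these lives make a ladder.

Thursday's: 5.96 min
Sunday's: 7.72 min
Tuesday's: 10.1 min

The last of these is still shorter than the 15 min allowed. The beta run sits a rung lower, with a life of 19.6 min, longer than its last reading at 10.0 min. Lowest stands complex with two exchanged, whose 1% in the beta run is less than the scatter of 2 percentage points.

So I reckoned reacted = 1 − exp(−κ[incoming ligand]t):

Thursday's: 91.9%
Tuesday's: 77.4%
Sunday's: 85.7%

That is a rise of 15 points. The forecast differed from this, giving 54%, 54% and 54% with no change, on the ground that “The rate therefore looks nearly independent of incoming ligand”.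

The flasks gave 92.7% on Thursday's, 77.3% on Tuesday's and 86.3% on Sunday's. Across the charges, it rises, by 15 points.

    leaving ligand + starting complex ⇌ idle adduct, settled at all times (K = 1510 L mol⁻¹)
    crystals ⇌ complex with two exchanged, rate k2*(cs2 - [complex with two exchanged]) while solid is left; crystals form when [complex with two exchanged] > cs2 (solubility = 6.10 mM, k = 0.0164 s⁻¹)
    starting complex + complex with one exchanged → side product (k = 0.0269 L mol⁻¹ s⁻¹)
    complex with one exchanged + incoming ligand ⇌ leaving ligand + complex with two exchanged (K = 41.0, k = 0.00595 L mol⁻¹ s⁻¹)
    starting complex + incoming ligand ⇌ leaving ligand + complex with one exchanged (K = 1.64, k = 0.00578 L mol⁻¹ s⁻¹)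

The charge of incoming ligand is the main reason for the spread: without its difference from Tuesday's charge, Thursday's falls from 92.7% to 77.3%. Thursday's still held 75% of its incoming ligand against 7.3% of its starting complex, and κ at that charge leaves 8.08% of starting complex. For the flask like Sunday's but with 0.043 M of incoming ligand, κ gives 38.8% reacted, and that flask reacted 37.3%.

The data were computed on assumed constants, and the scatter is random.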